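(All runs were computed on assumed constants; scatter was added.)

Count time from the first drop of the feed: the flask is asked at 12 min, twice its dosing time.

| flask | substrate | acid | remark | time |
|---|---|---|---|---|
| elm | 0.045 M (fed, over 6.0 min) | 0.96 mM | run made earlier; the fed solution adds 0.25 times the starting volume |  |
| oak | 0.070 M (fed, over 6.0 min) | 0.96 mM | run made earlier; the fed solution adds 0.25 times the starting volume |  |
| maple | 0.032 M (fed, over 6.0 min) | 0.48 mM | run made earlier; the fed solution adds 0.25 times the starting volume |  |
| flask | 0.032 M (fed, over 6.0 min) | 0.960 mM | the fed solution adds 0.25 times the starting volume | 12 min |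

- elm (time / min: substrate / %, target / %): 0.500: 7.6, 1.3; 1.33: 19.0, 2.1; 2.50: 33.2, 7.0; 4.00: 47.0, 15.7; 6.00: 59.7, 31.5; 8.00: 43.6, 45.7; 10.0: 33.3, 54.7
- oak (time / min: substrate / %, target / %): 0.833: 11.8, 0.7; 1.33: 19.8, 2.8; 2.00: 28.1, 5.1; 2.50: 32.4, 7.4; 4.00: 45.3, 17.4; 6.00: 56.5, 30.5; 10.0: 31.3, 54.9
- maple (time / min: substrate / %, target / %): 0.833: 12.9, 0.4; 1.33: 20.5, 1.2; 2.50: 37.4, 5.1; 5.00: 65.2, 14.7; 10.0: 52.4, 37.5

(readings scatter by 0.5 percentage points)

- acid is the free proton; pH is minus the decimal logarithm of its molar concentration
- percentages count the substrate that a species holds: one idle adduct counts as two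
- target is meant together with its idle adduct
- every charge counts on the volume at the start, and the solution that is fed holds the whole dose
- what was read earlier has a scatter of 0.5 percentage points, one standard deviation
- reactions considered so far: substrate + acid -> weak acid + acid + target; weak acid <-> conjugate base + acid; substrate -> weak acid + target; weak acid -> by-product carried off; substrate + target <-> idle adduct
- in an amount of target, one idle adduct counts as one target
- what has gone from substrate into another species counts as reacted, even if it can come back
- percentages count the whole charge, also what has not yet gone in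

- part of the substrate that has reacted at 12 min
- pH of the solution at 12 min

Ask first where this ends. The acid comes back in the step substrate + acid, and target is still climbing at the end of the elm run, from 45.7% to 54.7%, so take target as the end state and ask how fast it is approached.

Name the acid clock k, the target gained per minute per unit of free substrate, a pseudo-first-order constant. Read it in elm after the feed, by trapezoids:

k = Δtarget / ∫substrate dt = 0.129 min⁻¹

Test it. Oak, with more substrate, tracks elm in percent: 7.4% of target against 7.0% at 2.50 min. During the feed elm reads 0.145 min⁻¹. Maple, with half the acid, reads 0.0749 min⁻¹ during its feed, about half of elm's value. So let k follow c(acid).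

Now climb the ladder. The adduct's side store comes first: target already counts one unit of each adduct and one adduct counts as two, so the store holds twice the gap in the elm balance, 17.6% of the charge at 6.00 min and 24.0% at 10.0 min. Next comes the clock's half-life, 5.38 min, close to the feed time, and elm's free substrate reads 59.7% at the end of its feed. Last, 6.00 min remain, about one half-life. The flask has elm's acid, so start from elm's reading:

c(substrate) = 59.7% × exp(−k·6.00 min) = 27.6% of the charge

That makes 72.4% reacted. The diluted acid, 0.768 mM, gives pH 3.11.

The forecast says 73.5% and pH 3.09, holding that “k is nearly proportional to diluted charged acid”.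

The flask gives 72.9% reacted and pH 3.11.

    substrate + acid → weak acid + acid + target (k = 163 M⁻¹ min⁻¹)
    weak acid ⇌ conjugate base + acid, settled at all times (K = 7.90 × 10⁻⁵ M)
    substrate → weak acid + target (k = 0.00568 min⁻¹)
    weak acid → by-product carried off (k = 5.90 min⁻¹)
    substrate + target ⇌ idle adduct, settled at all times (K = 22.0 M⁻¹)

Put the clock on the flask: free substrate falls from 60.8% at 6.00 min to 27.1% at 12.0 min, a decay constant of 0.135 min⁻¹ against k = 0.129 min⁻¹. Now take the neighbour flask with 5.8 × 10⁻⁴ M of acid, all else held. Scale the clock by acid to k′ = 0.0778 min⁻¹. A portion of feed stays on average 9.00 min, so: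

left = 27% × exp((k − k′)·E) = 42.9%

That means 57.1% reacted. The neighbour flask stands at 40% left and 59.6% reacted.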